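## Analysis of the target

Conneotricone (23) is a depsidone: two benzene rings are tied together by a diaryl ether oxygen and by an aryl ester, so that a seven-membered dioxepinone lies between them, and one ring also carries a fused five-membered lactone (a phthalide). Ring A is labelled A1 (methyl), A2 (H), A3 (OH), A4 (CO2H), A5 (ether oxygen) and A6 (carbonyl of the seven-membered lactone); ring B is labelled B1 (oxygen of that lactone), B2 (CH2OH), B3 (OH), B4 (phthalide carbonyl), B5 (phthalide CH2) and B6 (ether oxygen). The molecule has no stereocentre and no stereogenic double bond, so the problem is one of constitution only: ring B is hexasubstituted, ring A pentasubstituted, and the ether oxygen has four ortho substituents. The sensitive points are the seven-membered aryl ester, which alkoxide or hydroxide opens, the B2 hydroxymethyl group, which with the B3 phenol is an ortho-hydroxybenzyl alcohol and ionises to a quinone methide in acid, and the salicylic acid at A3/A4. Two things make the synthesis hard: two fully ortho-substituted arenes must be joined through oxygen, and ring A has two carboxyl carbons (A4 and A6) on either side of that oxygen, of which only A6 may close onto B1. The strategy rests on the oxygen pattern of ring B: B1 and B3 bear oxygen in a 1,3 relation and B4, next to B3, bears a carboxyl carbon, which is the pattern of a cyclohexane-1,3-dione with an ester on the adjoining carbon. Read in that way, B5 and B6 are the β- and α-carbons of an enone whose α-substituent is the ring A aryloxy group, so the crowded ether can be brought in as a plain phenol ether and ring B grown on it as a saturated ring that is aromatised afterwards.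

## Retrosynthetic reasoning

**23 ⇒ 22.** The last bond made is a C–H bond: the B2 hydroxymethyl group is taken back to the aldehyde of 22. The benzylic alcohol is the one group of 23 that tolerates neither Lewis acid nor strong protic acid, whereas an aldehyde tolerates both. With the reduction last, every deprotection is finished before the alcohol exists. The forward step has to reduce an aldehyde beside two lactones and a free acid.

**22 ⇒ 20 (through 21).** The O–alkyl bonds of the tert-butyl ester on A4 and of the methyl ether on A3 are cut. Both groups are inert to base, hydrogen and carbodiimide, and both fall to one Lewis acid, the ether because it sits ortho to the carboxyl and is cleaved through a chelate. Nothing else in 20 carries an alkyl–oxygen bond that this reagent attacks.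

**20 ⇒ 19.** The ester C–O bond between the A6 carbonyl and the B1 oxygen is cut, which opens the seven-membered ring to the hydroxy acid 19. The cut is made here and not at the ether because the ether is the crowded bond and is better carried from the very start. In 19 the A6 acid is the only free carboxyl (A4 is still the tert-butyl ester) and the B1 hydroxyl is the only one within reach, so the regiochemistry of the closure is built into the substrate.

**19 ⇒ 17 (through 18).** The bond from B2 to its one-carbon substituent is cut. In 17, B2 is the last unsubstituted carbon of ring B and lies between two free phenols, the best moment for an ortho-directed one-carbon introduction. Earlier, an aldehyde would not survive the hydrogenolysis; later, only one phenol would be left to direct it. The one free carbon of ring A (A2) has no free phenol next to it and is not addressed.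

**17 ⇒ 15 (through 16).** The phthalide C–O bond and two benzyl–oxygen bonds are cut. In 15 the B5 arm is a benzyl ether and the A6 carboxyl a benzyl ester. One hydrogenolysis frees both, and the liberated alcohol closes onto the neighbouring B4 methyl ester. This is also where the two ring A carboxyls are told apart: A6 is benzyl and goes now, A4 is tert-butyl and stays.

**15 ⇒ 14.** Ring B is taken back by two hydrogens to the cyclohexane-1,3-dione 14. The gain is that all substituents of ring B can be set by carbonyl chemistry on a ring that is not yet an arene, with no substitution on a crowded benzene. The forward reaction must be an oxidation and not an elimination, so that the aryloxy group on B6 is kept.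

**14 ⇒ 11 + 12 (through 13).** The B4–B5 and B2–B3 bonds are cut, which gives the α-aryloxy enone 11 and dimethyl malonate 12. The enone fixes the regiochemistry: its β-carbon becomes B5 with the CH2O arm, its α-carbon becomes B6 with the ether oxygen, its methyl group becomes B2. The malonate supplies B4 with the future phthalide carbonyl, and B3. The forward step must achieve conjugate addition to an oxygen-substituted enone and a ring-closing acylation, with both ring A esters left alone.

**11 ⇒ 9 + 10, and 9 ⇒ 7 + 8.** The enone double bond is cut by a phosphonate olefination to keto phosphonate 9 and benzyloxyacetaldehyde 10. The bond between the ring A oxygen and the future B6 is cut by carbenoid O–H insertion to phenol 7 and diazo phosphonate 8. The phosphonate decides which α-carbon of the ketone is olefinated. The insertion runs without base, so an enolisable aryloxy ketone never meets base next to two ortho esters.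

**7 ⇒ 1 (through 2, 3, 5 and 6).** Ring A comes from orsellinic acid 1. Its own carboxyl is A6 and is benzylated (2), the non-chelated hydroxyl is methylated (3), the A4 carbon is added ortho to the remaining phenol as an aldehyde (5, through 4), oxidised (6) and tert-butylated (7). The phenol oxygen of 7 is the ether oxygen of the target.

## Alternatives that were turned down

**Alternative 1:** The disconnection is the B1–O ester bond, with ring B traced back to a non-aromatic quinone monoketal. In the forward sense the spiro ketal A2 is treated with acid: the acyloxy oxygen moves from B6 to B1 through a bridged dioxolanylium ion, the six-membered dioxinone grows to the seven-membered ring, and ring B aromatises to the depsidone A1. In its favour, one step delivers the whole tricyclic skeleton, and the carboxyl that enters the lactone is chosen by the earlier spiro-ketalisation; on the step count after the key step it is stronger than the chosen route. Against it for this target, A2 presupposes a hexasubstituted ring B arene already joined to ring A through the tetra-ortho-substituted ether. The dienone of A2 carries an electron-withdrawing butenolide, which disfavours both its formation by phenol oxidation and the cationic shift. The acid step also has to spare a benzylic acetate. A1 ends with a methyl ester on A4 and an acetate on the B2 arm, and neither can be removed without endangering the seven-membered aryl ester. The chosen route gives up the one-step ring formation but builds ring B by construction, needs no coupling to a crowded arene, and ends in deprotections the lactones tolerate.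

**Alternative 2:** The disconnection is through ring A (A1–A6 and A4–A5 bonds), with the ether oxygen carried on an alkyne. In the forward sense the pyrone ester A4 and the ring B aryloxypropiolate A5 undergo an inverse-demand cycloaddition and lose carbon dioxide to give the diaryl ether A3. In its favour, it is convergent, it makes the crowded ether without any aryl–oxygen coupling, and the two ring A carboxyls emerge already differentiated (methyl and tert-butyl), a point on which it equals the chosen route. Against it, the ring that is made de novo is the easier one: ring A is readily derived from orsellinic acid, while the hexasubstituted ring B of A5 must still be assembled by substitution chemistry and then turned into a hindered aryl ynol ether. The push-pull alkyne is a sluggish dienophile towards a pyrone that itself carries a donor methoxy group. A3 again holds a methyl ester on A4 that has to be cleaved beside two lactones. The chosen route uses the same idea of growing a ring around the ether oxygen, but applies it to ring B, where it removes the harder problem.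

**Alternative 3:** The disconnection is through ring B (B3–B4 and B5–B6 bonds) with no ring A attached. In the forward sense the silyloxyfuran A7 adds across the alkynoate A8, the oxygen bridge opens to a hydroquinone, and acid closes the lactone to give the phthalide A6. In its favour, ring B and the phthalide arise in one step with every substituent placed by construction, the B2 carbon is present from the start (the chosen route must add it late), and the two hydroquinone hydroxyls differ because one is chelated to the lactone carbonyl. Against it, the hardest bond is left for afterwards: the di-ortho-substituted B6 phenol of A6 must be joined to a ring A carbon that sits between two carboxyl groups. That requires an activated ring A electrophile with differentiated esters, made in several steps, and an intermolecular coupling at a tetra-ortho-substituted centre. The acetal on the B2 arm also has to come off with acid at a stage where the benzylic alcohol is exposed. The chosen route is longer in its linear sequence but contains no intermolecular aryl–oxygen bond formation at all.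

Key step: step 8

Remark: compounds 1, 8, 10 and 12 are taken to be commercial.
Remark: the alkene geometry of 11 is lost in step 8, so either isomer serves; the Z isomer is drawn.
Remark: "Ar" in 11, 13, 14 and 15 is ring A as 2-[(benzyloxy)carbonyl]-6-(tert-butoxycarbonyl)-5-methoxy-3-methylphenyl.

## Route

Step 1
Reactants: 1 orsellinic acid (2,4-dihydroxy-6-methylbenzoic acid)
Product: 2 benzyl 2,4-dihydroxy-6-methylbenzoate
Conditions: BnBr, KHCO3, DMF, rt
Reagents that add atoms: benzyl bromide, BrCc1ccccc1
Why: Carboxylate alkylation (SN2); hydrogencarbonate deprotonates only the acid, so the phenols stay free, and room temperature avoids decarboxylation of the resorcylic acid.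

Step 2
Reactants: 2 benzyl 2,4-dihydroxy-6-methylbenzoate
Product: 3 benzyl 2-hydroxy-4-methoxy-6-methylbenzoate
Conditions: MeI (1.05 equiv), K2CO3, acetone, reflux
Reagents that add atoms: iodomethane, CI
Why: Williamson etherification; the 2-hydroxyl is locked in a hydrogen bond to the ester carbonyl and is the poorer nucleophile, so the 4-hydroxyl (future A3 oxygen) is methylated selectively.

Step 3
Reactants: 3 benzyl 2-hydroxy-4-methoxy-6-methylbenzoate
Product: 5 benzyl 3-formyl-2-hydroxy-4-methoxy-6-methylbenzoate, via hydroxymethyl phenol 4 (not isolated)
Conditions: MgCl2, Et3N, (CH2O)n, MeCN, reflux; cold 1 M HCl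
Reagents that add atoms: paraformaldehyde (as formaldehyde), C=O
Why: Magnesium-mediated ortho-formylation of a phenol (Casnati–Skattebøl type); the magnesium phenoxide delivers formaldehyde to the only free ortho carbon to give 4, which a second formaldehyde oxidises by hydride transfer. The para carbon is not reached by this chelate-bound mechanism.

Step 4
Reactants: 5 benzyl 3-formyl-2-hydroxy-4-methoxy-6-methylbenzoate
Product: 6 3-[(benzyloxy)carbonyl]-2-hydroxy-6-methoxy-4-methylbenzoic acid
Conditions: NaClO2, NaH2PO4, 2-methylbut-2-ene, tBuOH–H2O, rt
Reagents that add atoms: sodium chlorite, [Na+].[O-]Cl=O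
Why: Pinnick oxidation of the aldehyde to the acid; the alkene scavenges hypochlorous acid so that the free carbon para to the phenol is not chlorinated.

Step 5
Reactants: 6 3-[(benzyloxy)carbonyl]-2-hydroxy-6-methoxy-4-methylbenzoic acid
Product: 7 1-benzyl 3-tert-butyl 2-hydroxy-4-methoxy-6-methylbenzene-1,3-dicarboxylate
Conditions: Me2NCH(OtBu)2, toluene, 80 °C
Reagents that add atoms: N,N-dimethylformamide di-tert-butyl acetal, CN(C)C(OC(C)(C)C)OC(C)(C)C
Why: Alkylative tert-butyl esterification with a formamide acetal; the carboxylate is alkylated at oxygen, so the hindrance around the carbonyl does not matter, and the chelated phenol, far less acidic, is left free.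

Step 6
Reactants: 7 1-benzyl 3-tert-butyl 2-hydroxy-4-methoxy-6-methylbenzene-1,3-dicarboxylate; 8 dimethyl (1-diazo-2-oxopropyl)phosphonate
Product: 9 1-benzyl 3-tert-butyl 2-{[1-(dimethoxyphosphoryl)-2-oxopropyl]oxy}-4-methoxy-6-methylbenzene-1,3-dicarboxylate (racemic)
Conditions: Rh2(OAc)4 (2 mol %), toluene, 80 °C, slow addition of 8
Reagents that add atoms: none
Why: Rhodium carbenoid O–H insertion into a phenol: the electrophilic carbenoid is taken up by the phenol oxygen and a proton shift gives the ether. The medium is neutral, so neither ester is touched and no enolate can attack the flanking esters. The new stereocentre is racemic and is destroyed in step 7.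

Step 7
Reactants: 9 the aryloxy keto phosphonate; 10 benzyloxyacetaldehyde
Product: 11 (Z)-3-(aryloxy)-5-(benzyloxy)pent-3-en-2-one carrying ring A, that is 1-benzyl 3-tert-butyl 2-{[(3Z)-5-(benzyloxy)-2-oxopent-3-en-3-yl]oxy}-4-methoxy-6-methylbenzene-1,3-dicarboxylate
Conditions: NaH, THF, 0 °C; then 10, 0 °C → rt
Reagents that add atoms: none
Why: Horner–Wadsworth–Emmons olefination of a β-keto phosphonate; the phosphonate carbon is the only site deprotonated, so the double bond forms at the aryloxy-bearing carbon without ambiguity. The isomer with acetyl trans to the CH2OBn group (Z) is expected to prevail, and the minor isomer is equally usable.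

Step 8
Reactants: 11 the α-aryloxy enone; 12 dimethyl malonate
Product: 14 methyl 6-[(benzyloxy)methyl]-5-(aryloxy)-2,4-dioxocyclohexane-1-carboxylate (mixture of diastereomers and enol forms), via open-chain Michael adduct 13 (not isolated)
Conditions: NaOMe (1.2 equiv), 12 (1.2 equiv), MeOH, 0 °C → reflux; then 1 M HCl, 0 °C
Reagents that add atoms: none
Why: This is a Michael–Dieckmann (Michael–Claisen) annulation of an enone with a malonate, the classical entry to dihydroresorcylates. The malonate anion adds to the β-carbon of 11 (B5), which forms the B4–B5 bond and gives keto diester 13 after proton transfer. Under the same alkoxide the methyl ketone is enolised at B2 and this enolate attacks one malonate ester carbonyl (B3) in a 6-exo-trig closure; loss of methoxide and deprotonation of the resulting 1,3-dione, the thermodynamic sink, pull the preceding equilibria forward. Ring B is thereby closed as a six-membered carbocycle with the aryloxy group on B6, the CH2O arm on B5 and the future lactone carbonyl on B4, a regiochemistry dictated by the enone. Three sp3 centres (B4, B5, B6) arise without control, two of them epimerisable, and all three vanish on aromatisation, so no stereochemical element has to be governed. The step needs 1,4-addition despite the donor oxygen on the α-carbon, which should hold because the aryloxy ring bears two ortho ester groups, is twisted out of conjugation and donates poorly. It also needs both ring A esters to stay intact: each is a di-ortho-substituted benzoate (tert-butyl on A4; benzyl on A6 between the methyl group and the ether oxygen), shielded from methoxide and from the hindered B6 enolate, whose attack would in any case give only a non-enolisable, reversible adduct. The other closures open to 13 would make four- or seven-membered rings and should not compete.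

Step 9
Reactants: 14 the cyclohexane-1,3-dione
Product: 15 methyl 3-(aryloxy)-2-[(benzyloxy)methyl]-4,6-dihydroxybenzoate
Conditions: I2 (20 mol %), DMSO, 80 °C
Reagents that add atoms: none
Why: Iodine-catalysed oxidative aromatisation of a cyclohexane-1,3-dione ester to a resorcylate: α-iodination at B4 or B6 and loss of HI give a cyclohexenedione that tautomerises to the arene, and DMSO returns HI to I2. It is a dehydrogenation, so the C–OAr bond on B6 is not involved.

Step 10
Reactants: 15 the resorcylate
Product: 17 3-(tert-butoxycarbonyl)-2-[(5,7-dihydroxy-1-oxo-1,3-dihydro-2-benzofuran-4-yl)oxy]-4-methoxy-6-methylbenzoic acid, via hydroxy ester acid 16 (not isolated)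
Conditions: H2 (1 atm), 10% Pd/C, THF–MeOH, rt; filter; PPTS (cat.), toluene, 50 °C
Reagents that add atoms: none
Why: Hydrogenolysis removes the benzyl ether on the B5 arm and the benzyl ester on A6 together; the freed CH2OH lies ortho to the B4 methyl ester and closes the phthalide (5-exo-trig lactonisation) with loss of methanol. The tert-butyl ester, the methyl ether and the diaryl ether are inert.

Step 11
Reactants: 17 the phthalide acid
Product: 19 3-(tert-butoxycarbonyl)-2-[(6-formyl-5,7-dihydroxy-1-oxo-1,3-dihydro-2-benzofuran-4-yl)oxy]-4-methoxy-6-methylbenzoic acid, via hydroxymethyl phthalide 18 (not isolated)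
Conditions: MgCl2, Et3N (excess), (CH2O)n, THF, reflux; cold 1 M HCl
Reagents that add atoms: paraformaldehyde (as formaldehyde), C=O
Why: Magnesium-mediated ortho-formylation as in step 3; B2 is the only unsubstituted carbon of ring B and is ortho to both phenoxides, while the free carbon of ring A has no free phenol beside it. The basic medium spares the tert-butyl ester.

Step 12
Reactants: 19 the formyl hydroxy acid
Product: 20 tert-butyl ester and methyl ether of the formyl depsidone (seven-membered lactone between the A6 carboxyl and the B1 oxygen; OMe on A3, CO2tBu on A4, CHO on B2, OH on B3)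
Conditions: DCC, DMAP (cat.), CH2Cl2, high dilution, 0 °C → rt
Reagents that add atoms: none
Why: Carbodiimide lactonisation (Steglich type), a 7-exo-trig closure of the kind used for depsidone hydroxy acids. The A6 acid is the only free carboxyl and the B1 hydroxyl the only one that can reach it, since the B3 hydroxyl is para to the ether carbon and chelated to the phthalide carbonyl.

Step 13
Reactants: 20 the protected formyl depsidone
Product: 22 formyl depsidone with free A3 phenol and A4 carboxylic acid (23 with CHO in place of CH2OH), via methyl ether acid 21 (not isolated)
Conditions: BCl3 (1 M in CH2Cl2, excess), CH2Cl2, −78 → 0 °C; ice-water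
Reagents that add atoms: none
Why: BCl3 cleaves the tert-butyl ester first and then the methyl ether ortho to the resulting carboxyl through a six-membered boron chelate, a selective demethylation that is standard for ortho-carbonyl methoxy groups. Aryl ester, phthalide and aldehyde carry no alkyl–oxygen bond that ionises under these conditions.

Step 14
Reactants: 22 the formyl depsidone acid
Product: 23 conneotricone
Conditions: NaBH4, THF–EtOH, −10 °C; cold 0.5 M HCl to pH 3
Reagents that add atoms: none
Why: Chemoselective borohydride reduction of the aryl aldehyde; at low temperature the two lactones and the carboxylate are not reduced. An acyl shift from the B1 oxygen to the new alcohol would need a nine-membered lactone and is not expected.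

## Compound list

1 | orsellinic acid (2,4-dihydroxy-6-methylbenzoic acid) | Cc1cc(O)cc(O)c1C(=O)O | starting material
2 | benzyl 2,4-dihydroxy-6-methylbenzoate | Cc1cc(O)cc(O)c1C(=O)OCc1ccccc1 | intermediate
3 | benzyl 2-hydroxy-4-methoxy-6-methylbenzoate | Cc1cc(OC)cc(O)c1C(=O)OCc1ccccc1 | intermediate
4 | benzyl 2-hydroxy-3-(hydroxymethyl)-4-methoxy-6-methylbenzoate (not isolated) | Cc1cc(OC)c(CO)c(O)c1C(=O)OCc1ccccc1 | intermediate
5 | benzyl 3-formyl-2-hydroxy-4-methoxy-6-methylbenzoate | Cc1cc(OC)c(C=O)c(O)c1C(=O)OCc1ccccc1 | intermediate
6 | 3-[(benzyloxy)carbonyl]-2-hydroxy-6-methoxy-4-methylbenzoic acid | Cc1cc(OC)c(C(=O)O)c(O)c1C(=O)OCc1ccccc1 | intermediate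
7 | 1-benzyl 3-tert-butyl 2-hydroxy-4-methoxy-6-methylbenzene-1,3-dicarboxylate | Cc1cc(OC)c(C(=O)OC(C)(C)C)c(O)c1C(=O)OCc1ccccc1 | intermediate
8 | dimethyl (1-diazo-2-oxopropyl)phosphonate | CC(=O)C(=[N+]=[N-])P(=O)(OC)OC | starting material
9 | 1-benzyl 3-tert-butyl 2-{[1-(dimethoxyphosphoryl)-2-oxopropyl]oxy}-4-methoxy-6-methylbenzene-1,3-dicarboxylate (racemic) | CC(=O)C(Oc1c(C(=O)OCc2ccccc2)c(C)cc(OC)c1C(=O)OC(C)(C)C)P(=O)(OC)OC | intermediate
10 | benzyloxyacetaldehyde | O=CCOCc1ccccc1 | starting material
11 | 1-benzyl 3-tert-butyl 2-{[(3Z)-5-(benzyloxy)-2-oxopent-3-en-3-yl]oxy}-4-methoxy-6-methylbenzene-1,3-dicarboxylate | CC(=O)/C(Oc1c(C(=O)OCc2ccccc2)c(C)cc(OC)c1C(=O)OC(C)(C)C)=C/COCc1ccccc1 | intermediate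
12 | dimethyl malonate | COC(=O)CC(=O)OC | starting material
13 | dimethyl 2-[3-(aryloxy)-1-(benzyloxy)-4-oxopentan-2-yl]propanedioate (diastereomer mixture, not isolated) | COC(=O)C(C(=O)OC)C(COCc1ccccc1)C(Oc1c(C(=O)OCc2ccccc2)c(C)cc(OC)c1C(=O)OC(C)(C)C)C(C)=O | intermediate
14 | methyl 5-(aryloxy)-6-[(benzyloxy)methyl]-2,4-dioxocyclohexane-1-carboxylate (diastereomer mixture) | COC(=O)C1C(COCc2ccccc2)C(Oc2c(C(=O)OCc3ccccc3)c(C)cc(OC)c2C(=O)OC(C)(C)C)C(=O)CC1=O | intermediate
15 | methyl 3-(aryloxy)-2-[(benzyloxy)methyl]-4,6-dihydroxybenzoate | COC(=O)c1c(O)cc(O)c(Oc2c(C(=O)OCc3ccccc3)c(C)cc(OC)c2C(=O)OC(C)(C)C)c1COCc1ccccc1 | intermediate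
16 | 3-(tert-butoxycarbonyl)-2-[4,6-dihydroxy-2-(hydroxymethyl)-3-(methoxycarbonyl)phenoxy]-4-methoxy-6-methylbenzoic acid (not isolated) | COC(=O)c1c(O)cc(O)c(Oc2c(C(=O)O)c(C)cc(OC)c2C(=O)OC(C)(C)C)c1CO | intermediate
17 | 3-(tert-butoxycarbonyl)-2-[(5,7-dihydroxy-1-oxo-1,3-dihydro-2-benzofuran-4-yl)oxy]-4-methoxy-6-methylbenzoic acid | Cc1cc(OC)c(C(=O)OC(C)(C)C)c(Oc2c(O)cc(O)c3c2COC3=O)c1C(=O)O | intermediate
18 | 3-(tert-butoxycarbonyl)-2-{[5,7-dihydroxy-6-(hydroxymethyl)-1-oxo-1,3-dihydro-2-benzofuran-4-yl]oxy}-4-methoxy-6-methylbenzoic acid (not isolated) | Cc1cc(OC)c(C(=O)OC(C)(C)C)c(Oc2c(O)c(CO)c(O)c3c2COC3=O)c1C(=O)O | intermediate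
19 | 3-(tert-butoxycarbonyl)-2-[(6-formyl-5,7-dihydroxy-1-oxo-1,3-dihydro-2-benzofuran-4-yl)oxy]-4-methoxy-6-methylbenzoic acid | Cc1cc(OC)c(C(=O)OC(C)(C)C)c(Oc2c(O)c(C=O)c(O)c3c2COC3=O)c1C(=O)O | intermediate
20 | formyl depsidone, A3 methyl ether, A4 tert-butyl ester | Cc1cc(OC)c(C(=O)OC(C)(C)C)c2c1C(=O)Oc1c(C=O)c(O)c3c(c1O2)COC3=O | intermediate
21 | formyl depsidone, A3 methyl ether, A4 free acid (not isolated) | Cc1cc(OC)c(C(=O)O)c2c1C(=O)Oc1c(C=O)c(O)c3c(c1O2)COC3=O | intermediate
22 | formyl depsidone with free A3 phenol and A4 acid | Cc1cc(O)c(C(=O)O)c2c1C(=O)Oc1c(C=O)c(O)c3c(c1O2)COC3=O | intermediate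
23 | conneotricone | Cc1cc(O)c(C(=O)O)c2c1C(=O)Oc1c(CO)c(O)c3c(c1O2)COC3=O | target

## Step count and risk

Total step count: 14. Longest linear sequence: 14 steps, from 1 to 23; 8, 10 and 12 enter as purchased materials.

**Step 8 (key step).** The likeliest failure is slow conjugate addition, because the α-oxygen makes the enone a less electrophilic, captodative acceptor. Side processes then gain ground: displacement of the acidic aryloxide from B6 by the malonate carbanion of 13 (three-membered ring closure), or methoxide exchange at the A6 benzyl ester. The fallback moves the ketone from the acceptor into the donor. Setting out from 7, rhodium-catalysed O–H insertion with methyl diazo(dimethoxyphosphoryl)acetate gives the aryloxy phosphonoacetate F1, and olefination with 10 gives methyl (Z)-2-(aryloxy)-4-(benzyloxy)but-2-enoate F2. This acceptor has no acidic α'-hydrogens and can be pushed harder. Methyl acetoacetate and NaOMe add through the central carbon to give keto triester F3, whose methyl ketone enolate closes onto the aryloxy-bearing ester (B1–B2 bond instead of B2–B3). The sequence comes back to the route at 14.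

**Step 6.** The phenol of 7 is hydrogen-bonded and flanked by two esters, so capture of the rhodium carbenoid may be slow, and carbene dimerisation or insertion into traces of water may then dominate. The fallback replaces carbenoid chemistry by a polar displacement. Dimethyl (2-oxopropyl)phosphonate is chlorinated with SO2Cl2 to dimethyl (1-chloro-2-oxopropyl)phosphonate F4, and the potassium phenoxide of 7 (K2CO3, DMF) is alkylated with it, as is done with α-chloro β-dicarbonyl compounds. The fallback sets out from 7 and returns at 9.

**Step 9.** Iodination may settle on B2, the most acidic carbon, from which no elimination is possible, and lead on to oxidation at that carbon. The HI formed may also cause partial loss of the tert-butyl ester. The fallback is a halogen-free, palladium-catalysed aerobic dehydrogenation (Pd(O2CCF3)2, 2-(dimethylamino)pyridine, TsOH, O2, DMSO, 80 °C). It acts through a palladium enolate and β-hydride elimination, and hence only at B4 or B6, where a β-hydrogen exists. It sets out from 14 and returns at 15 without new compounds.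

**Step 11.** The triply acidic substrate may form an insoluble magnesium salt and convert poorly, and the intermediate 18 may condense with unreacted 17 to a diarylmethane. The fallback changes the order of events. Setting out from 17, the seven-membered lactone is closed first with DCC to give depsidone F5, which has a single free phenol. F5 is then formylated ortho to that phenol by a Rieche reaction (Cl2CHOMe, TiCl4, CH2Cl2, 0 °C), the classical way to formylate depsidones. TiCl4 is expected to strip the tert-butyl ester at the same time, so the sequence returns at 21 (or at 20 if the ester survives), and step 13 follows.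

**Step 12.** The acid is di-ortho-substituted and the B1 phenol is hydrogen-bonded to the new aldehyde, so ring closure may be slower than the O-to-N acyl shift of the activated acid or than intermolecular esterification. The fallback separates activation from cyclisation. Setting out from 19, the acid is converted with 2,4,6-trifluoro-1,3,5-triazine and pyridine into the isolable acyl fluoride F6. Hindered acyl fluorides are stable and do not rearrange. F6 is then cyclised at high dilution with Cs2CO3 in MeCN, returning at 20.

## Further compounds

F1 | step 8 | 1-benzyl 3-tert-butyl 2-[1-(dimethoxyphosphoryl)-2-methoxy-2-oxoethoxy]-4-methoxy-6-methylbenzene-1,3-dicarboxylate | COC(=O)C(Oc1c(C(=O)OCc2ccccc2)c(C)cc(OC)c1C(=O)OC(C)(C)C)P(=O)(OC)OC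
F2 | step 8 | methyl (Z)-2-(aryloxy)-4-(benzyloxy)but-2-enoate carrying ring A as in 11 | COC(=O)/C(Oc1c(C(=O)OCc2ccccc2)c(C)cc(OC)c1C(=O)OC(C)(C)C)=C/COCc1ccccc1
F3 | step 8 | dimethyl 2-acetyl-4-(aryloxy)-3-[(benzyloxy)methyl]pentanedioate (diastereomer mixture) | COC(=O)C(C(C)=O)C(COCc1ccccc1)C(Oc1c(C(=O)OCc2ccccc2)c(C)cc(OC)c1C(=O)OC(C)(C)C)C(=O)OC
F4 | step 6 | dimethyl (1-chloro-2-oxopropyl)phosphonate | CC(=O)C(Cl)P(=O)(OC)OC
F0 | step 9 | none | none
F5 | step 11 | depsidone without the B2 substituent, A3 methyl ether, A4 tert-butyl ester | Cc1cc(OC)c(C(=O)OC(C)(C)C)c2c1C(=O)Oc1cc(O)c3c(c1O2)COC3=O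
F6 | step 12 | acyl fluoride of 19 (A6 carbonyl fluoride) | Cc1cc(OC)c(C(=O)OC(C)(C)C)c(Oc2c(O)c(C=O)c(O)c3c2COC3=O)c1C(F)=O
A1 | alternative 1 | depsidone with free B3 phenol, A3 methyl ether, A4 methyl ester, acetate on the B2 arm | Cc1cc(OC)c(C(=O)OC)c2c1C(=O)Oc1c(COC(C)=O)c(O)c3c(c1O2)COC3=O
A2 | alternative 1 | spiro quinone monoketal: ring A benzodioxinone spiro-linked at B6 to a cyclohexa-2,5-dienone ring B carrying the butenolide and the acetoxymethyl group | Cc1cc(OC)c(C(=O)OC)c2OC3(OC(=O)c12)C=C(COC(C)=O)C(=O)C4=C3COC4=O
A3 | alternative 2 | 1-tert-butyl 3-methyl 2-{[6-(acetoxymethyl)-5-(benzyloxy)-7-methoxy-1-oxo-1,3-dihydro-2-benzofuran-4-yl]oxy}-4-methoxy-6-methylbenzene-1,3-dicarboxylate | Cc1cc(OC)c(C(=O)OC)c(Oc2c(OCc3ccccc3)c(COC(C)=O)c(OC)c3c2COC3=O)c1C(=O)OC(C)(C)C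
A4 | alternative 2 | methyl 4-methoxy-6-methyl-2-oxo-2H-pyran-3-carboxylate | COC(=O)c1c(OC)cc(C)oc1=O
A5 | alternative 2 | tert-butyl 3-{[6-(acetoxymethyl)-5-(benzyloxy)-7-methoxy-1-oxo-1,3-dihydro-2-benzofuran-4-yl]oxy}prop-2-ynoate | CC(C)(C)OC(=O)C#COc1c(OCc2ccccc2)c(COC(C)=O)c(OC)c2c1COC2=O
A6 | alternative 3 | 5-(benzyloxy)-4,7-dihydroxy-6-[(methoxymethoxy)methyl]-2-benzofuran-1(3H)-one | O=C1OCc2c(O)c(OCc3ccccc3)c(COCOC)c(O)c12
A7 | alternative 3 | {[4-(benzyloxy)-3-[(methoxymethoxy)methyl]furan-2-yl]oxy}(tert-butyl)dimethylsilane | COCOCc1c(OCc2ccccc2)coc1O[Si](C)(C)C(C)(C)C
A8 | alternative 3 | methyl 4-hydroxybut-2-ynoate | COC(=O)C#CCO
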